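The route rests on cutting C13–C14 (iridal numbering). This is the sp3–sp2 bond between the CH2CH2 arm on the quaternary ring carbon C11 and the (E)-trisubstituted C14=C15 alkene. C13 lies two carbons from C11, so a vinyl group on C11 is a latent C12–C13 nucleophile. 9-BBN hydroboration and, in the same flask, B-alkyl Suzuki–Miyaura coupling with an (E)-alkenyl iodide already bearing the C16 acetate unite the two finished halves with alkene geometry retained. One half is the cyclohexane core (C6, C10, C11 stereocentres, Z-tetrasubstituted C7=C2 alkene, masked enal). The other is the C14–C24 chain. The precursors are vinylcyclohexanol 19 and iodide 29.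

Key step: step 15

Remark on numbering: C1 is the CHO carbon, C2 the alkene carbon bearing it, and C25 the methyl group on C2. C3–C5 form the oxypropyl arm, C6–C11 the cyclohexane ring, and C12–C24 the long side chain. TBS = tert-butyldimethylsilyl.

Assumption: the copper–phosphoramidite catalyst in step 1 is taken to induce on dienone 2 in the same sense as on cyclohex-2-enone. If the sense is opposite, the antipodal ligand is used.

Where each stereoelement is set:
- C6: step 1
- C11: step 3
- C10: step 5
- C7=C2 geometry: step 8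
- C14=C15 geometry: step 9
- C16: step 13
- C18=C19 geometry: comes with geranyl chloride 24

Step 1
Reactants: 1 tert-butyl(3-iodopropoxy)dimethylsilane; 2 4,4-dimethoxycyclohexa-2,5-dien-1-one
Product: 5 (S)-5-[3-(TBSO)propyl]-4,4-dimethoxycyclohex-2-en-1-one, via dialkylzinc 3 (not isolated), via zinc enolate 4 (not isolated)
Conditions: 1, Et2Zn, CuI (cat.), neat, 50 °C, volatiles off; then 2, Cu(OTf)2 (2 mol %), (R,S,S)-binaphthol-derived bis(1-phenylethyl)phosphoramidite (4 mol %), toluene, −25 °C
Reagents that add atoms: none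
Why: Copper-catalysed asymmetric conjugate addition of a functionalised dialkylzinc desymmetrises the prochiral quinone monoketal, and the chiral copper–phosphoramidite complex selects one enantiotopic enone face and so sets C6.

Step 2
Reactants: 5
Product: 7 (5S)-5-[3-(TBSO)propyl]-4,4-dimethoxy-6-methylcyclohex-2-en-1-one (both C6 ring epimers), via lithium dienolate 6 (not isolated)
Conditions: LDA, THF, −78 °C; MeI, −78 to −20 °C
Reagents that add atoms: iodomethane, CI
Why: Kinetic enolate alkylation should occur only at C11, since the ketal carbon blocks γ-deprotonation, and the new stereocentre is erased again in step 3.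

Step 3
Reactants: 7
Product: 9 (5S,6R)-5-[3-(TBSO)propyl]-6-(1-hydroxyethyl)-4,4-dimethoxy-6-methylcyclohex-2-en-1-one (carbinol epimers), via lithium dienolate 8 (not isolated)
Conditions: LDA, THF, −78 to −40 °C; CH3CHO, −78 °C; AcOH quench at −78 °C
Reagents that add atoms: acetaldehyde, CC=O
Why: In this aldol addition of a fully substituted enolate, allylic 1,2-strain with the C11 methyl pushes the C6 chain pseudoaxial, so acetaldehyde should enter anti to it and set quaternary C11 with C12 trans to C5.

Step 4
Reactants: 9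
Product: 10 (5S,6S)-5-[3-(TBSO)propyl]-6-ethenyl-4,4-dimethoxy-6-methylcyclohex-2-en-1-one
Conditions: Ph2S[OC(CF3)2Ph]2, CH2Cl2, rt
Reagents that add atoms: none
Why: Sulfurane dehydration under near-neutral conditions avoids retro-aldol cleavage, and because C11 is quaternary it can only eliminate toward the methyl group, giving the C12=C13 vinyl group.

Step 5
Reactants: 10
Product: 12 (4S,5S,6S)-6-[3-(TBSO)propyl]-5-ethenyl-4-hydroxy-4,5-dimethylcyclohex-2-en-1-one, via tertiary alcohol 11 (not isolated)
Conditions: MeLi, Et2O, −78 °C; then 0.5 M aq. HCl, THF, 0 °C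
Reagents that add atoms: methyllithium, [Li]C; water, O
Why: In the 1,2-addition to the non-enolisable enone, MeLi should enter on the face bearing the slim vinyl group, because the other face carries both the C11 methyl and the C6 chain; this sets C10, and the allylic dimethyl ketal then hydrolyses in the acidic work-up.

Step 6
Reactants: 12
Product: 14 (4S,5S,6S)-6-[3-(TBSO)propyl]-5-ethenyl-4-hydroxy-4,5-dimethylcyclohex-1-en-1-yl trifluoromethanesulfonate, via lithium enolate 13 (not isolated)
Conditions: LiBH(s-Bu)3 (2.2 equiv), THF, −78 °C; PhNTf2, −78 to 0 °C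
Reagents that add atoms: N-phenylbis(trifluoromethanesulfonimide), O=S(=O)(N(c1ccccc1)S(=O)(=O)C(F)(F)F)C(F)(F)F
Why: Conjugate hydride reduction removes the C8=C9 alkene and delivers the C7–C8 enolate regiospecifically, away from C6, and O-triflation traps it without touching the C6 stereocentre.

Step 7
Reactants: 14; 15 2-bromo-3,3-diethoxyprop-1-ene
Product: 18 (1S,5R,6S)-5-[3-(TBSO)propyl]-4-(3,3-diethoxyprop-1-en-2-yl)-6-ethenyl-1,6-dimethylcyclohex-3-en-1-ol, via alkenyllithium 16 (not isolated), via alkenylzinc bromide 17 (not isolated)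
Conditions: 15, n-BuLi, Et2O, −78 °C; ZnBr2, THF; then 14, Pd(PPh3)4 (5 mol %), THF, 45 °C
Reagents that add atoms: none
Why: Negishi alkenyl–alkenyl coupling of an enol triflate should attach the three-carbon C2/C1/C25 unit to C7 as a masked 2-substituted acrolein and tolerates the free tertiary alcohol when the zinc reagent is in excess.

Step 8
Reactants: 18
Product: 19 (1S,2S,3R,4Z)-3-[3-(TBSO)propyl]-4-(1,1-diethoxypropan-2-ylidene)-2-ethenyl-1,2-dimethylcyclohexan-1-ol
Conditions: (η6-naphthalene)Cr(CO)3 (20 mol %), H2 (70 atm), THF, 45 °C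
Reagents that add atoms: none
Why: In this tricarbonylchromium-catalysed 1,4-hydrogenation the diene must bind η4 in its s-cis form, so hydrogen adds to the termini C8 and C25, leaving the new methyl cis to C8 and the acetal carbon C1 cis to C6, while the isolated vinyl group is not a substrate.

Step 9
Reactants: 20 propargyl alcohol
Product: 22 (E)-3-iodo-2-methylprop-2-en-1-ol, via alkenylalane 21 (not isolated)
Conditions: AlMe3 (3 equiv), Cp2ZrCl2 (0.25 equiv), CH2Cl2, 0 °C to rt; I2, THF, −30 °C
Reagents that add atoms: trimethylaluminium, C[Al](C)C; iodine, II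
Why: Zirconium-catalysed syn-carboalumination places methyl on the internal and aluminium on the terminal alkyne carbon, and iodinolysis with retention fixes the E geometry of the future C14=C15 alkene.

Step 10
Reactants: 22
Product: 23 (E)-3-iodo-2-methylprop-2-enal
Conditions: MnO2, CH2Cl2, rt
Reagents that add atoms: none
Why: Allylic alcohol oxidation with MnO2 should stop at the enal without affecting the alkenyl iodide or its geometry.

Step 11
Reactants: 23; 24 geranyl chloride
Product: 26 rac-(1E,5E)-1-iodo-2,6,10-trimethylundeca-1,5,9-trien-3-ol, via geranylbarium chloride 25 (not isolated)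
Conditions: BaI2, lithium biphenylide, THF, rt; 24, −78 °C; then 23, −78 °C
Reagents that add atoms: none
Why: Allylbarium reagents add 1,2 to aldehydes through their unsubstituted α-terminus with retention of the allyl geometry, which should give the linear adduct with the E C18=C19 alkene intact.

Step 12
Reactants: 26
Product: 27 (1E,5E)-1-iodo-2,6,10-trimethylundeca-1,5,9-trien-3-one
Conditions: Dess–Martin periodinane, CH2Cl2, 0 °C, short contact
Reagents that add atoms: none
Why: Dess–Martin oxidation is mild enough that the β,γ-alkene should not move into conjugation.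

Step 13
Reactants: 27
Product: 28 (3R,1E,5E)-1-iodo-2,6,10-trimethylundeca-1,5,9-trien-3-ol
Conditions: (S)-2-methyl-CBS-oxazaborolidine (20 mol %), catecholborane, toluene, −78 °C
Reagents that add atoms: none
Why: In the Corey–Bakshi–Shibata reduction the α-methyl-β-iodoalkenyl group acts as the large substituent, so the (S)-catalyst should deliver hydride to give the R carbinol at C16, and catecholborane leaves the trisubstituted alkenes alone.

Step 14
Reactants: 28
Product: 29 (3R,1E,5E)-1-iodo-2,6,10-trimethylundeca-1,5,9-trien-3-yl acetate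
Conditions: Ac2O, pyridine, DMAP (cat.), CH2Cl2, 0 °C to rt
Reagents that add atoms: acetic anhydride, CC(=O)OC(C)=O
Why: Standard O-acylation proceeds with retention at C16.

Step 15
Reactants: 19; 29
Product: 31 coupled C1 diethyl acetal C3 TBS ether C16 acetate, via B-alkylborane 30 (not isolated)
Conditions: 19, 9-BBN (3 equiv), THF, rt to 40 °C; then H2O, 29, Pd(dppf)Cl2 (10 mol %), AsPh3, Cs2CO3, DMF, rt
Reagents that add atoms: none
Why: 9-BBN adds syn and anti-Markovnikov to the only monosubstituted alkene of 19, the C12=C13 vinyl group on C11, placing boron on C13, while the tetrasubstituted C7=C2 alkene is inert and the C10 hydroxyl merely consumes reagent. Base converts borane 30 into a borate, zerovalent palladium inserts into the C14–I bond of 29 with retention, the primary alkyl group passes from boron to palladium, and reductive elimination forms C13–C14; the reaction type is the B-alkyl Suzuki–Miyaura coupling of alkenyl iodides. No ring is closed and no stereocentre is created, and the E geometry of C14=C15 fixed in step 9 is carried through unchanged. The step needs insertion into C–I to win over ionisation of the C16 allylic acetate, which the much faster oxidative addition to the iodide at room temperature and the hindered secondary position of the acetate should secure. It also needs reductive elimination to outrun β-hydride elimination, for which the wide bite angle of dppf is chosen, and a base mild enough (Cs2CO3 in wet DMF) to leave acetate, acetal and silyl ether untouched.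

Step 16
Reactants: 31
Product: 32 C3 hydroxy Z-enal bearing the C16 acetate
Conditions: 48 % aq. HF, MeCN, 0 °C
Reagents that add atoms: water, O
Why: Fluoride-driven silyl ether cleavage and acid-catalysed hydrolysis of the allylic acetal should occur together under mildly acidic conditions that leave the acetate, the tertiary alcohol and the C7=C2 geometry unchanged.

Step 17
Reactants: 32; 33 myristoyl chloride
Product: 34 target CNP0184857.1
Conditions: 33, pyridine, DMAP (cat.), CH2Cl2, 0 °C
Reagents that add atoms: none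
Why: In this chemoselective esterification only the primary C3 hydroxyl should react, because the C10 tertiary alcohol next to quaternary C11 is too hindered.

Compound list
1 | tert-butyl(3-iodopropoxy)dimethylsilane | CC(C)(C)[Si](C)(C)OCCCI | starting material
2 | 4,4-dimethoxycyclohexa-2,5-dien-1-one | COC1(OC)C=CC(=O)C=C1 | starting material
3 | bis[3-(TBSO)propyl]zinc | CC(C)(C)[Si](C)(C)OCCC[Zn]CCCO[Si](C)(C)C(C)(C)C | intermediate
4 | alkylzinc enolate from the conjugate addition | CC(C)(C)[Si](C)(C)OCCC[Zn]OC1=C[C@H](CCCO[Si](C)(C)C(C)(C)C)C(OC)(OC)C=C1 | intermediate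
5 | (S)-5-[3-(TBSO)propyl]-4,4-dimethoxycyclohex-2-en-1-one | O=C1C=CC(OC)(OC)[C@@H](CCCO[Si](C)(C)C(C)(C)C)C1 | intermediate
6 | lithium cross-conjugated dienolate of 5 | [Li]OC1=C[C@H](CCCO[Si](C)(C)C(C)(C)C)C(OC)(OC)C=C1 | intermediate
7 | (5S)-5-[3-(TBSO)propyl]-4,4-dimethoxy-6-methylcyclohex-2-en-1-one, C6 ring epimers | O=C1C=CC(OC)(OC)[C@@H](CCCO[Si](C)(C)C(C)(C)C)C1C | intermediate
8 | lithium cross-conjugated dienolate of 7 | [Li]OC1=C(C)[C@H](CCCO[Si](C)(C)C(C)(C)C)C(OC)(OC)C=C1 | intermediate
9 | (5S,6R)-5-[3-(TBSO)propyl]-6-(1-hydroxyethyl)-4,4-dimethoxy-6-methylcyclohex-2-en-1-one, carbinol epimers | O=C1C=CC(OC)(OC)[C@@H](CCCO[Si](C)(C)C(C)(C)C)[C@]1(C)C(C)O | intermediate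
10 | (5S,6S)-5-[3-(TBSO)propyl]-6-ethenyl-4,4-dimethoxy-6-methylcyclohex-2-en-1-one | O=C1C=CC(OC)(OC)[C@@H](CCCO[Si](C)(C)C(C)(C)C)[C@]1(C)C=C | intermediate
11 | (1S,5S,6S)-5-[3-(TBSO)propyl]-6-ethenyl-4,4-dimethoxy-1,6-dimethylcyclohex-2-en-1-ol | C[C@]1(O)C=CC(OC)(OC)[C@@H](CCCO[Si](C)(C)C(C)(C)C)[C@]1(C)C=C | intermediate
12 | (4S,5S,6S)-6-[3-(TBSO)propyl]-5-ethenyl-4-hydroxy-4,5-dimethylcyclohex-2-en-1-one | C[C@]1(O)C=CC(=O)[C@@H](CCCO[Si](C)(C)C(C)(C)C)[C@]1(C)C=C | intermediate
13 | lithium C7–C8 enolate from conjugate reduction of 12 | C[C@]1(O)CC=C(O[Li])[C@@H](CCCO[Si](C)(C)C(C)(C)C)[C@]1(C)C=C | intermediate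
14 | (4S,5S,6S)-6-[3-(TBSO)propyl]-5-ethenyl-4-hydroxy-4,5-dimethylcyclohex-1-en-1-yl triflate | C[C@]1(O)CC=C(OS(=O)(=O)C(F)(F)F)[C@@H](CCCO[Si](C)(C)C(C)(C)C)[C@]1(C)C=C | intermediate
15 | 2-bromo-3,3-diethoxyprop-1-ene | C=C(Br)C(OCC)OCC | starting material
16 | (3,3-diethoxyprop-1-en-2-yl)lithium | [Li]C(=C)C(OCC)OCC | intermediate
17 | (3,3-diethoxyprop-1-en-2-yl)zinc bromide | Br[Zn]C(=C)C(OCC)OCC | intermediate
18 | (1S,5R,6S)-5-[3-(TBSO)propyl]-4-(3,3-diethoxyprop-1-en-2-yl)-6-ethenyl-1,6-dimethylcyclohex-3-en-1-ol | C[C@]1(O)CC=C(C(=C)C(OCC)OCC)[C@@H](CCCO[Si](C)(C)C(C)(C)C)[C@]1(C)C=C | intermediate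
19 | (1S,2S,3R,4Z)-3-[3-(TBSO)propyl]-4-(1,1-diethoxypropan-2-ylidene)-2-ethenyl-1,2-dimethylcyclohexan-1-ol | CC(C)(C)[Si](C)(C)OCCC[C@@H]1/C(=C(/C)C(OCC)OCC)CC[C@](C)(O)[C@@]1(C)C=C | intermediate
20 | propargyl alcohol | C#CCO | starting material
21 | (E)-alkenylalane aluminium alkoxide | C[Al](C)/C=C(\C)CO[Al](C)C | intermediate
22 | (E)-3-iodo-2-methylprop-2-en-1-ol | I/C=C(\C)CO | intermediate
23 | (E)-3-iodo-2-methylprop-2-enal | I/C=C(\C)C=O | intermediate
24 | geranyl chloride, (E)-1-chloro-3,7-dimethylocta-2,6-diene | ClC/C=C(\C)CCC=C(C)C | starting material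
25 | geranylbarium chloride | Cl[Ba]C/C=C(\C)CCC=C(C)C | intermediate
26 | rac-(1E,5E)-1-iodo-2,6,10-trimethylundeca-1,5,9-trien-3-ol | I/C=C(\C)C(O)C/C=C(\C)CCC=C(C)C | intermediate
27 | (1E,5E)-1-iodo-2,6,10-trimethylundeca-1,5,9-trien-3-one | I/C=C(\C)C(=O)C/C=C(\C)CCC=C(C)C | intermediate
28 | (3R,1E,5E)-1-iodo-2,6,10-trimethylundeca-1,5,9-trien-3-ol | I/C=C(\C)[C@@H](C/C=C(\C)CCC=C(C)C)O | intermediate
29 | (3R,1E,5E)-1-iodo-2,6,10-trimethylundeca-1,5,9-trien-3-yl acetate | I/C=C(\C)[C@@H](C/C=C(\C)CCC=C(C)C)OC(C)=O | intermediate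
30 | C13 B-alkyl-9-borabicyclo[3.3.1]nonane from 19 | CC(C)(C)[Si](C)(C)OCCC[C@@H]1/C(=C(/C)C(OCC)OCC)CC[C@](C)(O)[C@@]1(C)CCB1C2CCCC1CCC2 | intermediate
31 | coupled product: C1 diethyl acetal, C3 TBS ether, C10 alcohol, (16R)-acetate, 2Z,14E,18E | CC(C)(C)[Si](C)(C)OCCC[C@@H]1/C(=C(/C)C(OCC)OCC)CC[C@](C)(O)[C@@]1(C)CC/C=C(\C)[C@@H](C/C=C(\C)CCC=C(C)C)OC(C)=O | intermediate
32 | C3 hydroxy Z-enal with the (16R)-acetate (target lacking the myristoyl group) | OCCC[C@@H]1/C(=C(/C)C=O)CC[C@](C)(O)[C@@]1(C)CC/C=C(\C)[C@@H](C/C=C(\C)CCC=C(C)C)OC(C)=O | intermediate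
33 | myristoyl chloride (tetradecanoyl chloride) | CCCCCCCCCCCCCC(=O)Cl | starting material
34 | CNP0184857.1 | CCCCCCCCCCCCCC(=O)OCCC[C@@H]1/C(=C(/C)C=O)CC[C@](C)(O)[C@@]1(C)CC/C=C(\C)[C@@H](C/C=C(\C)CCC=C(C)C)OC(C)=O | target

Total step count: 17
Longest linear sequence: 11 steps (steps 1–8, then 15–17)

Steps most likely to fail

Step 8. The congested 2,3-disubstituted diene may not reach the planar s-cis geometry needed for η4 binding to chromium. Hydrogen uptake could then stall, or double-bond migration could take over. The fallback sets out from 12 and returns at 19. It builds the alkene by steric differentiation of two geminal halides.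
- Conjugate reduction of 12 with [(Ph3P)CuH]6 should give the saturated hydroxy ketone F1.
- Dibromomethylenation (CBr4, PPh3) should give the 1,1-dibromoalkene F2.
- Palladium-catalysed mono-methylation with Me2Zn should engage the less hindered C–Br bond, the one cis to C8H2, and give the (Z)-1-bromoethylidene compound F3.
- Deprotonation of the hydroxyl group, bromine–lithium exchange with t-BuLi and trapping with DMF should give, with retention, the Z-enal F4.
- HC(OEt)3 with PPTS converts F4 into 19.

Step 5. Facial selectivity in the addition to C10 may be poor or reversed, because one face is flanked by the vinyl group and the other by the C11 methyl and the C6 chain. The fallback sets out from 10 and returns at 12. It inverts the roles of carbon and oxygen.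
- Methylenation with Ph3P=CH2 should give the cross-conjugated triene F5.
- Peracid epoxidation of the exocyclic, most electron-rich alkene from the more accessible face puts oxygen, not carbon, on that face and should give the spiro-epoxide F6.
- LiBHEt3 opens the epoxide at its CH2 terminus to 11, which the acid work-up of step 5 turns into 12.

Step 3. The aldol addition may reverse, or acetaldehyde may transfer a proton to the hindered enolate. Either would hold back formation of the quaternary centre. The fallback sets out from 7 and returns at 10, so it also bypasses step 4.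
- Dienolate 8 is added irreversibly to phenyl vinyl sulfoxide, again anti to the C6 chain, to give the γ-keto sulfoxide F7.
- Thermolysis (toluene, 110 °C, CaCO3) should eliminate the sulfinyl group in a syn fashion and leave the vinyl group of 10.

Further compounds
F1 | step 8 | (2S,3S,4S)-2-[3-(TBSO)propyl]-3-ethenyl-4-hydroxy-3,4-dimethylcyclohexan-1-one | C[C@]1(O)CCC(=O)[C@@H](CCCO[Si](C)(C)C(C)(C)C)[C@]1(C)C=C
F2 | step 8 | 4-(dibromomethylidene) analogue of F1 | C[C@]1(O)CCC(=C(Br)Br)[C@@H](CCCO[Si](C)(C)C(C)(C)C)[C@]1(C)C=C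
F3 | step 8 | (Z)-4-(1-bromoethylidene) compound, bromine cis to C6 | CC(C)(C)[Si](C)(C)OCCC[C@@H]1/C(=C(/C)Br)CC[C@](C)(O)[C@@]1(C)C=C
F4 | step 8 | Z-enal of the vinyl core | CC(C)(C)[Si](C)(C)OCCC[C@@H]1/C(=C(/C)C=O)CC[C@](C)(O)[C@@]1(C)C=C
F5 | step 5 | C10 methylidene triene from 10 | C=C1C=CC(OC)(OC)[C@@H](CCCO[Si](C)(C)C(C)(C)C)[C@]1(C)C=C
F6 | step 5 | C10 spiro-epoxide, oxygen cis to the C11 methyl group | C1O[C@]12C=CC(OC)(OC)[C@@H](CCCO[Si](C)(C)C(C)(C)C)[C@]2(C)C=C
F7 | step 3 | C11 2-(phenylsulfinyl)ethyl enone, sulfur epimers | O=C1C=CC(OC)(OC)[C@@H](CCCO[Si](C)(C)C(C)(C)C)[C@]1(C)CCS(=O)c1ccccc1
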